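**The vessel.** The closed, stirred vessel held Q under G, and Q left by two routes: with dissolved Z to Q.Z, or by itself to L.

Q 1.0 M; G 140 mM (held); time 12 min

    G ⇌ Z, rate k1*(csat - [Z]) (k1 = 4.5 /min, csat = 140 mM)
    D ⇌ Q.Z, rate k2*(cs2 - [Q.Z]) while solid is left; crystals form when [Q.Z] > cs2 (cs2 = 0.33 M, k2 = 5.9 /min)
    Z → J (k3 = 0.035 /min)
    Q + Z → Q.Z (k4 = 2.5 /M/min)
    Q → L (k5 = 0.33 /min)
    Z + Q.Z → Z.Q.Z (k6 = 0.058 /M/min)

- amounts and yields of Q.Z count D too
- given per volume of solution although it is solid: D
- at the start none of Z is dissolved
- run time (flask): 12 min

- Q.Z and D together at 12 min, in percent of the Q charged
- concentration of Z in solution at 3.0 min, in percent of saturation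
- the change that raises the amount of Q.Z and D together at 12 min, in percent of the Q charged most ("none" if none brings more than 2 percentage points) (autumn / winter / midnight / spring / none)
- amount of Q.Z and D together at 12 min, in percent of the Q charged, after spring

- autumn: doubling the dissolution coefficient of step 2, all else as stated
- winter: doubling the saturation concentration of G, all else as stated
- midnight: doubling the solubility in step 2, all else as stated
- spring: doubling the transfer coefficient of step 1, all else as stated

**End state.** Even without capture, the route to L left 1.91% of Q by 12 min, so I reckoned the yield as a split of Q between the routes.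

**First extreme.** Suppose c(Z) stood at 140 mM throughout. Capture then ran at 0.350 /min against 0.33 /min for L, which gave the saturation share, the capture rate of Q over capture plus L rate (the selectivity): 51.5%.

**Second extreme.** Suppose transfer just fed capture by the full charge. Then c(Z) was 90.0 mM and the share 40.5%.

**Between them.** I reckoned Z to adjust in 0.143 min, faster than the 2.1 min half-life of Q by the L route, so I expected c(Z) to follow falling Q upward. Apart from that brief start, I placed the share between the extremes and took their midpoint, 46.0%. I let Q.Z bleed to Z.Q.Z at saturated c(Z) for the whole run, which in my reckoning kept 90.7% of it, so my y came to 41.7%.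

**Other answers.** With c(Z) at 110 mM, I put Q at 3.0 min at 0.163 M, which put sat at 91.7%. The crystal settings do not enter my share, and when I scored each change by that share, my choice was winter. In my reckoning spring raised the low end to 110 mM, giving 43.9%.

**The forecast.** It gave 41%, 90%, winter and 44%, on these grounds: “Doubling the saturation concentration raises Z and so the selectivity far more than faster transfer does”.

**The flask.** The flask gave 40.4%, 89.3%, winter with a gain of 13 percentage points, and 43.8% after spring. At 12.0 min in the flask, Q went to L at 0.95 times its rate to Q.Z, a late share of 51.3%, close to the saturation share of 51.5%, but by 2.40 min the route to L had 78% of its turnover up to 12 min behind it. In the flask stopped at 3.0 min, Q.Z stood at 34.2% against 48.3% of L, a running share of 41.5%, less than the saturation share, with 17% of the charged Q still there.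

The numbers belong to no real substance; the result is computed.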